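**Retrosynthetic overview**
1. Last disconnection C9–C10: the ten-membered carbocycle is closed by an intramolecular Nozaki–Hiyama–Kishi addition of the C10 vinyl iodide of seco aldehyde 22 to its C9 aldehyde, which gives 23 directly with every other function already in place.
2. Enabling feature: C9 is a carbinol bonded to C10, the α-carbon of the C1(10)/C14 enoate (a β-hydroxy-α-alkylidene ester), and the chain between them is pre-bent by three cis elements: the cis-fused C6/C7 γ-lactone, the cis C4/C5 oxirane and the (Z)-C1=C10 iodoenoate.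
3. Oxirane C4–C5 from the (Z)-alkene by epoxidation on the face flanked by the lactone oxygen; C8 angelate and C9 aldehyde from a glyceraldehyde acetonide unit.
4. C6–C7 bond and lactone C–O bond: indium Barbier allylation–lactonization that unites enal 8 (from neryl acetate) with allyl bromide 12 (from (R)-glyceraldehyde acetonide) and sets C6 and C7 from C8.
5. Ring order: γ-lactone (step 8), oxirane (step 12), ten-membered carbocycle (step 15).

Key step: step 15

Remark: atoms carry germacranolide numbers (C1=C10 enoate with C14 ester, C4/C5 oxirane with C15 methyl, C6/C7 lactone carbons, C8 angelate, C9 carbinol, C11–C13 α-methylene lactone); read this way the SMILES shows a ring-cis C1(10) alkene, a cis 4,5-oxirane (C3 and C6 cis) and a cis-fused 6,12-lactone, and the route is planned for exactly this array.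

**Route**

Step 1
Reactants: 1 neryl acetate [(2Z)-3,7-dimethylocta-2,6-dien-1-yl acetate]
Product: 2 (2Z)-5-(3,3-dimethyloxiran-2-yl)-3-methylpent-2-en-1-yl acetate (racemic at the oxirane carbon)
Conditions: mCPBA (1.0 equiv), CH2Cl2, 0 °C
Reagents that add atoms: mCPBA, OOC(=O)c1cccc(Cl)c1
Why: Prilezhaev epoxidation should select the electron-rich distal trisubstituted alkene because the other alkene is deactivated by the allylic acetoxy group; the new stereocenter is cleaved off in step 2.

Step 2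
Reactants: 2 (2Z)-5-(3,3-dimethyloxiran-2-yl)-3-methylpent-2-en-1-yl acetate
Product: 3 (2Z)-3-methyl-6-oxohex-2-en-1-yl acetate
Conditions: H5IO6, THF/H2O, 0 °C
Reagents that add atoms: none
Why: Acid-mediated opening of the epoxide by water at the tertiary carbon followed by periodate glycol cleavage (Malaprade) should excise the terminus as acetone and leave the epoxide oxygen as the C1 aldehyde oxygen, without touching the (Z)-allylic acetate.

Step 3
Reactants: 3 (2Z)-3-methyl-6-oxohex-2-en-1-yl acetate; 4 methyl (triphenylphosphoranylidene)acetate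
Product: 6 methyl (2Z,6Z)-8-acetoxy-2-iodo-6-methylocta-2,6-dienoate, via iodo ylide 5 (not isolated)
Conditions: 4, N-iodosuccinimide, CH2Cl2, −20 °C; then 3, −20 °C to rt
Reagents that add atoms: N-iodosuccinimide, O=C1CCC(=O)N1I
Why: Iodination of the stabilized ylide and Wittig olefination of the aliphatic aldehyde should place the ester trans to the chain, giving the (Z)-2-iodoenoate in which iodine (the future C9–C10 bond) is cis to C2.

Step 4
Reactants: 6 methyl (2Z,6Z)-8-acetoxy-2-iodo-6-methylocta-2,6-dienoate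
Product: 7 methyl (2Z,6Z)-8-hydroxy-2-iodo-6-methylocta-2,6-dienoate
Conditions: K2CO3 (0.2 equiv), MeOH, 0 °C
Reagents that add atoms: none
Why: Base-catalysed methanolysis of the primary allylic acetate is fast at 0 °C and degenerate at the methyl ester, so only the C6 hydroxyl should be unveiled.

Step 5
Reactants: 7 methyl (2Z,6Z)-8-hydroxy-2-iodo-6-methylocta-2,6-dienoate
Product: 8 methyl (2Z,6Z)-2-iodo-6-methyl-8-oxoocta-2,6-dienoate
Conditions: MnO2 (excess), CH2Cl2, rt
Reagents that add atoms: none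
Why: MnO2 oxidizes allylic alcohols chemoselectively under neutral heterogeneous conditions, which should keep the (Z)-C4=C5 geometry of the neral-type enal and leave the vinyl iodide alone.

Step 6
Reactants: 9 (4R)-2,2-dimethyl-1,3-dioxolane-4-carbaldehyde; 10 methyl acrylate
Product: 11 methyl 2-{hydroxy[(4R)-2,2-dimethyl-1,3-dioxolan-4-yl]methyl}prop-2-enoate (both carbinol epimers)
Conditions: 10 (excess), DABCO (0.5 equiv), 1,4-dioxane/H2O, rt
Reagents that add atoms: none
Why: Morita–Baylis–Hillman reaction of an activated α-alkoxy aldehyde; the dioxolane stereocenter (future C8) is retained and the new carbinol center may stay a mixture because step 7 destroys it.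

Step 7
Reactants: 11 methyl 2-{hydroxy[(4R)-2,2-dimethyl-1,3-dioxolan-4-yl]methyl}prop-2-enoate
Product: 12 methyl (2Z)-2-(bromomethyl)-3-[(4S)-2,2-dimethyl-1,3-dioxolan-4-yl]prop-2-enoate
Conditions: N-bromosuccinimide, Me2S, CH2Cl2, 0 °C to rt
Reagents that add atoms: N-bromosuccinimide, O=C1CCC(=O)N1Br
Why: Corey–Kim-type activation of the allylic alcohol and SN2' attack of bromide should convert both carbinol epimers into the same thermodynamically preferred (Z)-2-(bromomethyl)alk-2-enoate under non-acidic conditions that keep the acetonide.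

Step 8
Reactants: 8 methyl (2Z,6Z)-2-iodo-6-methyl-8-oxoocta-2,6-dienoate; 12 methyl (2Z)-2-(bromomethyl)-3-[(4S)-2,2-dimethyl-1,3-dioxolan-4-yl]prop-2-enoate
Product: 14 methyl (2Z,6Z)-7-[(2S,3S)-3-[(4S)-2,2-dimethyl-1,3-dioxolan-4-yl]-4-methylidene-5-oxooxolan-2-yl]-2-iodo-6-methylhepta-2,6-dienoate, via hydroxy ester 13 (not isolated)
Conditions: indium powder, THF/H2O (1:1), rt; then crude extract, PPTS (cat.), toluene, 50 °C
Reagents that add atoms: none
Why: Indium-mediated Barbier allylation adds 1,2 to the enal through a chair Zimmerman–Traxler transition state with the γ-substituent cis to CH2In axial (6,7-syn adduct), C7 being attacked anti to the C8–C9 bond of the dioxolane in the conformer where H8 eclipses the alkene (A1,3 strain), which should set C6 and C7 from C8; PPTS then closes the cis-fused γ-lactone by transesterification, and indium metal does not touch the vinyl iodide.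

Step 9
Reactants: 14 methyl (2Z,6Z)-7-[(2S,3S)-3-[(4S)-2,2-dimethyl-1,3-dioxolan-4-yl]-4-methylidene-5-oxooxolan-2-yl]-2-iodo-6-methylhepta-2,6-dienoate
Product: 15 methyl (2Z,6Z)-7-[(2S,3R)-3-[(1S)-1,2-dihydroxyethyl]-4-methylidene-5-oxooxolan-2-yl]-2-iodo-6-methylhepta-2,6-dienoate
Conditions: AcOH/H2O (4:1), rt
Reagents that add atoms: none
Why: Acid-catalysed hydrolysis of the terminal isopropylidene acetal is placed here because no acid-labile oxirane is present yet, and the lactone should not migrate to O8 at room temperature.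

Step 10
Reactants: 15 methyl (2Z,6Z)-7-[(2S,3R)-3-[(1S)-1,2-dihydroxyethyl]-4-methylidene-5-oxooxolan-2-yl]-2-iodo-6-methylhepta-2,6-dienoate
Product: 16 methyl (2Z,6Z)-7-[(2S,3R)-3-[(1S)-2-{[tert-butyl(dimethyl)silyl]oxy}-1-hydroxyethyl]-4-methylidene-5-oxooxolan-2-yl]-2-iodo-6-methylhepta-2,6-dienoate
Conditions: TBSCl (1.05 equiv), imidazole, CH2Cl2, 0 °C
Reagents that add atoms: TBSCl, CC(C)(C)[Si](C)(C)Cl
Why: Silylation with TBSCl/imidazole should be selective for the primary C9 hydroxyl over the hindered secondary C8 hydroxyl.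

Step 11
Reactants: 16 methyl (2Z,6Z)-7-[(2S,3R)-3-[(1S)-2-{[tert-butyl(dimethyl)silyl]oxy}-1-hydroxyethyl]-4-methylidene-5-oxooxolan-2-yl]-2-iodo-6-methylhepta-2,6-dienoate; 17 angelic acid [(2Z)-2-methylbut-2-enoic acid]
Product: 19 methyl (2Z,6Z)-7-[(2S,3S)-3-[(1S)-2-{[tert-butyl(dimethyl)silyl]oxy}-1-{[(2Z)-2-methylbut-2-enoyl]oxy}ethyl]-4-methylidene-5-oxooxolan-2-yl]-2-iodo-6-methylhepta-2,6-dienoate, via mixed anhydride 18 (not isolated)
Conditions: 17, 2,4,6-trichlorobenzoyl chloride, Et3N, toluene, rt; then 16, 70 °C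
Reagents that add atoms: none
Why: Yamaguchi esterification through the preformed 2,4,6-trichlorobenzoyl mixed anhydride should acylate the hindered C8 hydroxyl with retention at C8 and, run without DMAP, avoid isomerization of the angelate to the tiglate.

Step 12
Reactants: 19 methyl (2Z,6Z)-7-[(2S,3S)-3-[(1S)-2-{[tert-butyl(dimethyl)silyl]oxy}-1-{[(2Z)-2-methylbut-2-enoyl]oxy}ethyl]-4-methylidene-5-oxooxolan-2-yl]-2-iodo-6-methylhepta-2,6-dienoate
Product: 20 methyl (2Z)-5-[(2R,3S)-3-[(2R,3R)-3-[(1S)-2-{[tert-butyl(dimethyl)silyl]oxy}-1-{[(2Z)-2-methylbut-2-enoyl]oxy}ethyl]-4-methylidene-5-oxooxolan-2-yl]-2-methyloxiran-2-yl]-2-iodopent-2-enoate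
Conditions: mCPBA (1.1 equiv), NaHCO3, CH2Cl2, 0 °C
Reagents that add atoms: mCPBA, OOC(=O)c1cccc(Cl)c1
Why: Prilezhaev epoxidation should select the only electron-rich alkene (C4=C5), and with H6 held in the alkene plane by A1,3 strain with the C3 methylene the peracid should attack the face flanked by the lactone oxygen and not the face shielded by C7 and its cis C8 side chain, giving the cis (4R,5S) oxirane (5,6-threo).

Step 13
Reactants: 20 methyl (2Z)-5-[(2R,3S)-3-[(2R,3R)-3-[(1S)-2-{[tert-butyl(dimethyl)silyl]oxy}-1-{[(2Z)-2-methylbut-2-enoyl]oxy}ethyl]-4-methylidene-5-oxooxolan-2-yl]-2-methyloxiran-2-yl]-2-iodopent-2-enoate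
Product: 21 methyl (2Z)-5-[(2R,3S)-3-[(2R,3R)-3-[(1S)-2-hydroxy-1-{[(2Z)-2-methylbut-2-enoyl]oxy}ethyl]-4-methylidene-5-oxooxolan-2-yl]-2-methyloxiran-2-yl]-2-iodopent-2-enoate
Conditions: HF·pyridine, excess pyridine, THF, 0 °C
Reagents that add atoms: none
Why: Pyridine-buffered HF·pyridine cleaves the primary silyl ether under weakly acidic conditions that should suppress O8-to-O9 acyl migration and spare the trisubstituted oxirane.

Step 14
Reactants: 21 methyl (2Z)-5-[(2R,3S)-3-[(2R,3R)-3-[(1S)-2-hydroxy-1-{[(2Z)-2-methylbut-2-enoyl]oxy}ethyl]-4-methylidene-5-oxooxolan-2-yl]-2-methyloxiran-2-yl]-2-iodopent-2-enoate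
Product: 22 methyl (2Z)-2-iodo-5-[(2R,3S)-2-methyl-3-[(2R,3S)-4-methylidene-3-[(1S)-1-{[(2Z)-2-methylbut-2-enoyl]oxy}-2-oxoethyl]-5-oxooxolan-2-yl]oxiran-2-yl]pent-2-enoate
Conditions: Dess–Martin periodinane, NaHCO3, CH2Cl2, 0 °C to rt; used crude
Reagents that add atoms: none
Why: Buffered Dess–Martin oxidation should give the α-acyloxy aldehyde without epimerization at C8, acyl migration or over-oxidation.

Step 15
Reactants: 22 methyl (2Z)-2-iodo-5-[(2R,3S)-2-methyl-3-[(2R,3S)-4-methylidene-3-[(1S)-1-{[(2Z)-2-methylbut-2-enoyl]oxy}-2-oxoethyl]-5-oxooxolan-2-yl]oxiran-2-yl]pent-2-enoate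
Product: 23 methyl (1(10)E,4R,5S,6R,7R,8S,9S)-8-angeloyloxy-4,5-epoxy-9-hydroxygermacra-1(10),11(13)-dien-12,6-olid-14-oate (target; ring-cis C1(10) enoate)
Conditions: CrCl2 (20 equiv), NiCl2 (0.2 equiv), degassed DMSO/THF (3:1), rt, 22 added by syringe pump to a final 2 mM
Reagents that add atoms: none
Why: Zerovalent nickel, formed from NiCl2 by CrCl2, inserts into the C10–I bond of 22, the vinyl group passes to chromium and the vinylchromium dichloride adds to the C9 aldehyde (Nozaki–Hiyama–Kishi reaction; the closest precedent is the chromium-mediated vinyl iodide–aldehyde closure of medium and large carbocycles, in which α-haloenoates and α-haloenones are known donors). The ten-membered ring closes in a 10-exo-trig mode, made possible because the cis-fused C6/C7 lactone, the cis C4/C5 oxirane and the (Z)-C1=C10 iodoenoate already hold C9 and C10 on the same side of the chain. C9 is the only new stereocenter: ring formation forces C7 to lie gauche to the incoming C10, and with the C8–O bond anti to the forming bond (polar Felkin–Anh alignment) only the transition state leading to the 8,9-threo (9S) carbinol lets the bulky chromium alkoxide sit pseudo-equatorially, outside the ring. The C1(10) geometry is secured by retention in the vinylchromium and, independently, by the tether, which lets C9 bond to C10 only on the side cis to C2, so that any (E)-iodide that equilibrates through the chromium allenolate should be funnelled into the same ring-cis enoate. The step needs chemoselectivity for the C–I bond and the aldehyde beside the α-methylene lactone, oxirane and angelate, which the mild non-basic CrCl2/DMSO system should provide, and ring closure over oligomerization, which slow addition at high dilution should secure.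

**Compound list**
1 | neryl acetate, (2Z)-3,7-dimethylocta-2,6-dien-1-yl acetate | CC(C)=CCC/C(C)=C\COC(C)=O | starting material
2 | (2Z)-5-(3,3-dimethyloxiran-2-yl)-3-methylpent-2-en-1-yl acetate | CC1(C)OC1CC/C(C)=C\COC(C)=O | intermediate
3 | (2Z)-3-methyl-6-oxohex-2-en-1-yl acetate | O=CCC/C(C)=C\COC(C)=O | intermediate
4 | methyl (triphenylphosphoranylidene)acetate | COC(=O)C=P(c1ccccc1)(c1ccccc1)c1ccccc1 | starting material
5 | methyl iodo(triphenylphosphoranylidene)acetate (iodo ylide) | COC(=O)C(I)=P(c1ccccc1)(c1ccccc1)c1ccccc1 | intermediate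
6 | methyl (2Z,6Z)-8-acetoxy-2-iodo-6-methylocta-2,6-dienoate | COC(=O)/C(I)=C/CC/C(C)=C\COC(C)=O | intermediate
7 | methyl (2Z,6Z)-8-hydroxy-2-iodo-6-methylocta-2,6-dienoate | COC(=O)/C(I)=C/CC/C(C)=C\CO | intermediate
8 | methyl (2Z,6Z)-2-iodo-6-methyl-8-oxoocta-2,6-dienoate | COC(=O)/C(I)=C/CC/C(C)=C\C=O | intermediate
9 | (4R)-2,2-dimethyl-1,3-dioxolane-4-carbaldehyde | O=C[C@H]1COC(C)(C)O1 | starting material
10 | methyl acrylate | C=CC(=O)OC | starting material
11 | methyl 2-{hydroxy[(4R)-2,2-dimethyl-1,3-dioxolan-4-yl]methyl}prop-2-enoate (both carbinol epimers) | C=C(C(=O)OC)C(O)[C@H]1COC(C)(C)O1 | intermediate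
12 | methyl (2Z)-2-(bromomethyl)-3-[(4S)-2,2-dimethyl-1,3-dioxolan-4-yl]prop-2-enoate | COC(=O)/C(CBr)=C/[C@H]1COC(C)(C)O1 | intermediate
13 | dimethyl (2Z,6Z,8S,9S)-9-[(4S)-2,2-dimethyl-1,3-dioxolan-4-yl]-8-hydroxy-2-iodo-6-methyl-10-methylideneundeca-2,6-dienedioate (hydroxy ester) | COC(=O)C(=C)[C@@H]([C@@H](O)/C=C(C)\CC/C=C(\I)C(=O)OC)[C@H]1COC(C)(C)O1 | intermediate
14 | methyl (2Z,6Z)-7-[(2S,3S)-3-[(4S)-2,2-dimethyl-1,3-dioxolan-4-yl]-4-methylidene-5-oxooxolan-2-yl]-2-iodo-6-methylhepta-2,6-dienoate | C=C1C(=O)O[C@@H](/C=C(C)\CC/C=C(\I)C(=O)OC)[C@H]1[C@H]1COC(C)(C)O1 | intermediate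
15 | methyl (2Z,6Z)-7-[(2S,3R)-3-[(1S)-1,2-dihydroxyethyl]-4-methylidene-5-oxooxolan-2-yl]-2-iodo-6-methylhepta-2,6-dienoate | C=C1C(=O)O[C@@H](/C=C(C)\CC/C=C(\I)C(=O)OC)[C@H]1[C@H](O)CO | intermediate
16 | methyl (2Z,6Z)-7-[(2S,3R)-3-[(1S)-2-{[tert-butyl(dimethyl)silyl]oxy}-1-hydroxyethyl]-4-methylidene-5-oxooxolan-2-yl]-2-iodo-6-methylhepta-2,6-dienoate | C=C1C(=O)O[C@@H](/C=C(C)\CC/C=C(\I)C(=O)OC)[C@H]1[C@H](O)CO[Si](C)(C)C(C)(C)C | intermediate
17 | angelic acid, (2Z)-2-methylbut-2-enoic acid | C/C=C(/C)C(=O)O | starting material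
18 | (2Z)-2-methylbut-2-enoic 2,4,6-trichlorobenzoic anhydride (mixed anhydride) | C/C=C(/C)C(=O)OC(=O)c1c(Cl)cc(Cl)cc1Cl | intermediate
19 | methyl (2Z,6Z)-7-[(2S,3S)-3-[(1S)-2-{[tert-butyl(dimethyl)silyl]oxy}-1-{[(2Z)-2-methylbut-2-enoyl]oxy}ethyl]-4-methylidene-5-oxooxolan-2-yl]-2-iodo-6-methylhepta-2,6-dienoate | C=C1C(=O)O[C@@H](/C=C(C)\CC/C=C(\I)C(=O)OC)[C@H]1[C@H](OC(=O)/C(C)=C\C)CO[Si](C)(C)C(C)(C)C | intermediate
20 | methyl (2Z)-5-[(2R,3S)-3-[(2R,3R)-3-[(1S)-2-{[tert-butyl(dimethyl)silyl]oxy}-1-{[(2Z)-2-methylbut-2-enoyl]oxy}ethyl]-4-methylidene-5-oxooxolan-2-yl]-2-methyloxiran-2-yl]-2-iodopent-2-enoate | C=C1C(=O)O[C@@H]([C@@H]2O[C@]2(C)CC/C=C(\I)C(=O)OC)[C@H]1[C@H](OC(=O)/C(C)=C\C)CO[Si](C)(C)C(C)(C)C | intermediate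
21 | methyl (2Z)-5-[(2R,3S)-3-[(2R,3R)-3-[(1S)-2-hydroxy-1-{[(2Z)-2-methylbut-2-enoyl]oxy}ethyl]-4-methylidene-5-oxooxolan-2-yl]-2-methyloxiran-2-yl]-2-iodopent-2-enoate | C=C1C(=O)O[C@@H]([C@@H]2O[C@]2(C)CC/C=C(\I)C(=O)OC)[C@H]1[C@H](OC(=O)/C(C)=C\C)CO | intermediate
22 | methyl (2Z)-2-iodo-5-[(2R,3S)-2-methyl-3-[(2R,3S)-4-methylidene-3-[(1S)-1-{[(2Z)-2-methylbut-2-enoyl]oxy}-2-oxoethyl]-5-oxooxolan-2-yl]oxiran-2-yl]pent-2-enoate | C=C1C(=O)O[C@@H]([C@@H]2O[C@]2(C)CC/C=C(\I)C(=O)OC)[C@H]1[C@H](OC(=O)/C(C)=C\C)C=O | intermediate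
23 | methyl (1(10)E,4R,5S,6R,7R,8S,9S)-8-angeloyloxy-4,5-epoxy-9-hydroxygermacra-1(10),11(13)-dien-12,6-olid-14-oate | C=C1C(=O)O[C@@H]2[C@H]1[C@H](OC(=O)/C(C)=C\C)[C@@H](O)/C(C(=O)OC)=C\CC[C@@]1(C)O[C@@H]21 | target

**Totals and risks**

Total step count: 15. Longest linear sequence: 13 steps (steps 1–5, then 8–15).

Steps most likely to fail:

Step 15 (key step). The vinylchromium may add to the other face of the aldehyde through the open-chain Felkin-type arrangement, giving the C9 epimer, or intermolecular coupling may compete with ring closure. In the fallback C9 is set by hydride delivery instead of by the C–C bond formation. It sets out from 22: the ring closure is run as before and the resulting 9-epimer of 23 F1 is oxidized with Dess–Martin periodinane (NaHCO3, CH2Cl2) to the C9 ketone of 23 F2, which is reduced under Luche conditions (NaBH4, CeCl3·7H2O, MeOH, −78 °C). Hydride should enter anti to the C8–O bond from the outer face of the ring, which for a ketone gives the 8,9-threo alcohol; cerium and low temperature should keep the α-methylene lactone from conjugate reduction. The sequence comes back to the route at 23.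

Step 8. The allylindium may react on the other face of C7 (anti to the dioxolane oxygen instead of anti to the C8–C9 bond), giving the syn adduct with C6 and C7 both inverted relative to C8. In the fallback the mirror-image bromide is used and C8 is corrected by inversion at the acylation stage. It sets out from 8: (4S)-2,2-dimethyl-1,3-dioxolane-4-carbaldehyde F3 (commercial) is taken through the Morita–Baylis–Hillman reaction with 10 to the enantiomeric adduct F4 and through the bromination of step 7 to the (4R)-bromide F5. Indium coupling of F5 with 8 should then give the 8-epi hydroxy ester F6 (C6 and C7 as in the target) and, after PPTS, the 8-epi lactone acetonide F7; hydrolysis as in step 9 gives the 8-epi diol F8 and silylation as in step 10 the 8-epi silyl ether F9. Mitsunobu esterification of F9 with 17 (PPh3, DIAD, toluene, 0 °C) inverts C8 and, because the carboxylate acts as nucleophile without acyl activation, should not isomerize the angelate. The sequence comes back to the route at 19.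

Step 12. Facial selectivity of the undirected peracid epoxidation may be poor (attack from the C7 side gives the 4,5-bis-epimeric oxirane), or the peracid may oxidize the vinyl iodide. In the fallback, substrate control is replaced by catalyst control in a Shi epoxidation (fructose-derived ketone catalyst of the matching enantiomeric series, Oxone, K2CO3 buffer, MeCN/dimethoxymethane/H2O, 0 °C), whose dioxirane is not expected to attack the electron-poor iodoenoate. It sets out from 19 and comes back to the route at 20; no new compound is made (F0).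

Further compounds
F1 | step 15 | 9-epimer of 23 (9R carbinol) | C=C1C(=O)O[C@@H]2[C@H]1[C@H](OC(=O)/C(C)=C\C)[C@H](O)/C(C(=O)OC)=C\CC[C@@]1(C)O[C@@H]21
F2 | step 15 | C9 ketone of 23 (9-oxo compound) | C=C1C(=O)O[C@@H]2[C@H]1[C@H](OC(=O)/C(C)=C\C)C(=O)/C(C(=O)OC)=C\CC[C@@]1(C)O[C@@H]21
F3 | step 8 | (4S)-2,2-dimethyl-1,3-dioxolane-4-carbaldehyde | O=C[C@@H]1COC(C)(C)O1
F4 | step 8 | methyl 2-{hydroxy[(4S)-2,2-dimethyl-1,3-dioxolan-4-yl]methyl}prop-2-enoate (both carbinol epimers) | C=C(C(=O)OC)C(O)[C@@H]1COC(C)(C)O1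
F5 | step 8 | methyl (2Z)-2-(bromomethyl)-3-[(4R)-2,2-dimethyl-1,3-dioxolan-4-yl]prop-2-enoate | COC(=O)/C(CBr)=C/[C@@H]1COC(C)(C)O1
F6 | step 8 | dimethyl (2Z,6Z,8S,9S)-9-[(4R)-2,2-dimethyl-1,3-dioxolan-4-yl]-8-hydroxy-2-iodo-6-methyl-10-methylideneundeca-2,6-dienedioate | COC(=O)C(=C)[C@@H]([C@@H](O)/C=C(C)\CC/C=C(\I)C(=O)OC)[C@@H]1COC(C)(C)O1
F7 | step 8 | methyl (2Z,6Z)-7-[(2S,3S)-3-[(4R)-2,2-dimethyl-1,3-dioxolan-4-yl]-4-methylidene-5-oxooxolan-2-yl]-2-iodo-6-methylhepta-2,6-dienoate | C=C1C(=O)O[C@@H](/C=C(C)\CC/C=C(\I)C(=O)OC)[C@H]1[C@@H]1COC(C)(C)O1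
F8 | step 8 | methyl (2Z,6Z)-7-[(2S,3R)-3-[(1R)-1,2-dihydroxyethyl]-4-methylidene-5-oxooxolan-2-yl]-2-iodo-6-methylhepta-2,6-dienoate | C=C1C(=O)O[C@@H](/C=C(C)\CC/C=C(\I)C(=O)OC)[C@H]1[C@@H](O)CO
F9 | step 8 | methyl (2Z,6Z)-7-[(2S,3R)-3-[(1R)-2-{[tert-butyl(dimethyl)silyl]oxy}-1-hydroxyethyl]-4-methylidene-5-oxooxolan-2-yl]-2-iodo-6-methylhepta-2,6-dienoate | C=C1C(=O)O[C@@H](/C=C(C)\CC/C=C(\I)C(=O)OC)[C@H]1[C@@H](O)CO[Si](C)(C)C(C)(C)C
F0 | step 12 | none | none
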